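Time is what the red run is asked about: at the one temperature of these flasks, how much of its Sub is Prd at 26 min?

all flasks: Cat 0.100 mM

| run | Sub | Rgt | time |
|---|---|---|---|
| amber | 50.0 mM | 50.0 mM |  |
| ochre | 30.0 mM | 30.0 mM |  |
| teal | 50.0 mM | 150 mM |  |
| blue | 150 mM | 50.0 mM |  |
| red | 17.0 mM | 17.0 mM | 26 min |

| amber run: time / min | amber run: [Prd] / mM | ochre run: time / min | ochre run: [Prd] / mM | teal run: time / min | teal run: [Prd] / mM | blue run: time / min | blue run: [Prd] / mM |
|---|---|---|---|---|---|---|---|
| 1.0 | 1.44 | 1.0 | 0.98 | 1.0 | 0.06 | 1.0 | 1.86 |
| 2.3 | 3.88 | 2.3 | 2.48 | 2.3 | 0.58 | 2.3 | 4.18 |
| 5.2 | 7.75 | 5.2 | 5.88 | 5.2 | 1.15 | 5.2 | 8.64 |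
| 12 | 17.18 | 12 | 12.40 | 12 | 3.09 | 12 | 18.50 |
| 26 | 32.37 | 26 | 22.21 | 26 | 6.64 | 26 | 32.46 |

(standard deviation of a reading: 0.2 mM)

- Overall: Sub + Rgt -> Prd, with Cat as catalyst.
- Constant volume, constant temperature.
- Bound and free are read together.
- "The second partner" is Rgt.
- An order is taken over about fifteen percent of the charge, up and down.

- order of the initial rate in [Rgt], near the charge of the amber run, the rate being that where two percent of its Sub are Prd
- order of the initial rate in [Sub], near the charge of the amber run, the rate being that where two percent of its Sub are Prd (one fixed amount of Prd, the same in the runs compared)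
- the ochre run starts with 20.0 mM less of Sub and of Rgt than the amber run, and with no Prd. Compared where both hold the same amount of Sub, once fifteen percent of what the ochre run was charged with has turned into Prd, is the ochre run faster, slower or alike (within a tenth)?
- Prd in the red run at 26 min, as a share of the Sub charged
- which of these the readings show (the product binds the substrate / nothing beyond the main steps / the catalyst dies in pairs / the two partners rest in a complex)

I work with what is left, not with what is made. Sub left, bound forms counted, is the charge less Prd. Sub and Rgt go one for one, so a flask charged equally keeps them equal. My measure is the share rate: the natural log of left-before over left-after, divided by the time between, which is the fraction of what is left that goes per minute (an apparent first-order rate constant).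

First link: is the ochre run simply the amber run later on (a same-excess comparison)? The amber run falls from 32.8 mM to 17.6 mM between 12 min and 26 min:

share rate, amber = 0.0444 /min

At that rate the amber run needs 12.0 min to go from 30.0 mM to its last amount. The ochre run took 12 min to reach 17.6 mM, about the same time, although the amber run had used 20.0 mM of Sub by then. So I treat the red run as the ochre run with its clock moved on.

Second link: the last interval of the ochre run ends at 7.79 mM left, which gives its late share rate:

share rate, ochre, late = 0.0582 /min

Third link: at that rate the ochre run passes the red charge at

clock shift = 12.6 min

The red run at 26 min therefore lies that far beyond the last ochre reading: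

left, red = 3.74 mM, so 78.0% made

The weak link is holding the share rate constant. The earlier ochre interval gives 0.0463 /min, less than the late value, so it climbs as the amount left falls. I let it climb by the same step once more:

share rate, tail = 0.0701 /min
left, red = 3.22 mM, so 81.0% made

I commit to that figure. The forecast is lower: 76%, with orders −0.3 in Rgt and 0.3 in Sub, the ochre run alike, and the two partners rest in a complex, on the ground “A further 12.6 min gives about 4 mM left, so about 76%.”

The red run comes to 82.3%. Near the charge of the amber run, the initial rate has order −1.3 in Rgt and 1.9 in Sub. The readings show the two partners rest in a complex, on these steps: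

    Cat + Sub → Cat.Sub (1500 /M/min)
    Cat.Sub + Rgt → Prd + Cat (11820 /M/min)
    Sub + Rgt ⇌ Sub.Rgt, settled at all times (259.0 /M)

That leaves 3.01 mM of Sub in the red run, bound forms counted. Once the ochre run has made the share of Prd asked about, its rate of making Prd over that of the amber run is 1.0, so the two are alike. Going from 7.79 mM to that amount in 12.6 min takes a share rate of 0.0754 /min, higher than my late ochre value of 0.0582 /min and my tail value of 0.0701 /min.

Readings and results come from a simulation for an exercise; noise was put on by code.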